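- A small charge of pre-initiator, the same 51 mM in red, ochre and the new flask, gave me a common yardstick, so I counted monomer in chains per pre-initiator charged, a degree of polymerisation reckoned on the charge.

| flask | free monomer | pre-initiator | remark | time |
|---|---|---|---|---|
| red | 1 M | 51 mM | run made earlier |  |
| ochre | 2.2 M | 51 mM | run made earlier |  |
| flask | 1.5 M | 51 mM |  | 3.0 h |

| red: time / min | red: monomer in chains / % | ochre: time / min | ochre: monomer in chains / % |
|---|---|---|---|
| 3.00 | 3.4 | 3.00 | 4.0 |
| 6.00 | 7.7 | 6.00 | 5.9 |
| 12.0 | 11.2 | 12.0 | 6.1 |
| 25.0 | 9.5 | 25.0 | 5.1 |
| 50.0 | 9.0 | 50.0 | 4.6 |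
| 120 | 7.0 | 120 | 3.9 |

(readings scatter by 0.5 percentage points)

* time up to 3.0 h at which monomer in chains stands highest
* the amount of monomer in chains, in percent of the free monomer charged, at that time
* earliest time at which at least nineteen twentieths of that best amount are there
* latest time at which they still are

- Red's top reading, 11.2% at 12.0 min, stood higher than its neighbours, and it gives the moles of monomer in chains at that reading per mole of pre-initiator charged, n = 2.20.
- Ochre's top reading, 6.1%, is a lower percentage, yet it gives n = 2.63, more than red.
- The peak percentage is n times the pre-initiator charge, divided by the free monomer charge. I assumed that n grows steadily with free monomer, which put the new flask above 7.47% and below 8.95%.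
- These are bounds from readings, not walls: each reading scatters by 0.5 percentage points, and a true peak may fall between samples.
- I tightened the bracket by taking n as linear in the logarithm of the free monomer charge. For the new flask that gave n = 2.42, hence 8.23%.
- The forecast, “Interpolating as a power law in monomer”, said 8.3% at 0.18 h, with a window from 0.14 h to 0.26 h. That lay inside my bracket, slightly above my figure.
- The new flask peaked at 8.49% at 0.183 h, with its window from 0.130 h to 0.277 h. This was inside the bracket, with n = 2.50.

    free monomer + living end → monomer in chains + living end, rate k1*[living end]*[free monomer] (k = 0.0634 M⁻¹ s⁻¹)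
    free monomer + monomer in chains → side product (k = 0.0126 M⁻¹ s⁻¹)
    free monomer + initiator → living end + monomer in chains (k = 0.00198 M⁻¹ s⁻¹)
    living end + monomer in chains → dead end (k = 0.00580 M⁻¹ s⁻¹)
    pre-initiator → initiator (k = 0.0173 s⁻¹)

- The count n says nothing of side product, which held 69.2% of the free monomer charged in the new flask at its best time, beside 21.8% still free. I then put red's n on the neighbour charged with 0.90 M of free monomer and the same pre-initiator, which gave 12.5%. That neighbour's best was 11.7%.

The runs are calculated for an exercise; noise was put on by code.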